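**Retrosynthetic overview**

1. The target is a 2-arylbenzofuran (ring A = benzo ring C3a–C7a, ring B = the 2-aryl group, plus the furan ring) with CHO at C3, OH at C4, prenyl at C5 and OMe at C6. The last operations are desilylation of the ring B phenol and adjustment of a C3 methyl ester to the aldehyde.
2. The C5 prenyl group comes from a C4–O 1,1-dimethylallyl ether by aromatic Claisen shift, and the C4 hydroxyl from an isopropyl ether.
3. Key disconnection O1–C7a: O1 on C7a is meta to the oxygens on C4 and C6, and C7 carries hydrogen. The bond is therefore made by attack of a keto ester enolate oxygen on a C7–C7a aryne, generated from a bromide at C7, the position where a 2,4-dialkoxyphenyl ring brominates by itself.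
4. The aryne precursor is an α-aryl β-keto ester, made by C-acylation of a (5-bromo-2,4-dialkoxyphenyl)acetate with a ring B aroyl chloride. The two fragments come from paeonol and 4-hydroxy-2-methoxybenzoic acid.
5. Ring order: rings A and B are bought; the furan ring is the only ring formed, in step 7.

Key step: step 7

Remark on the chemistry: the future C4 oxygen is carried through the key step as an isopropyl ether and not as a third methyl ether. BCl3 can then free it on the strength of the alkyl group and does not have to tell three methyl ethers apart by chelation alone. The acylation of step 6 is run with a sodium amide base and the aryne closure of step 7 with a lithium amide base, so the keto ester passes through its sodium enolate in step 6 and through its lithium enolate in step 7. The target has no stereocentre and no stereogenic double bond.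

**Route**

Step 1
Reactants: 1 1-(2-hydroxy-4-methoxyphenyl)ethan-1-one (paeonol)
Product: 2 1-[4-methoxy-2-(propan-2-yloxy)phenyl]ethan-1-one
Conditions: 2-bromopropane, K2CO3, DMF, 70 °C
Reagents that add atoms: 2-bromopropane, CC(C)Br
Why: Williamson etherification, in which carbonate in DMF frees the phenoxide from its hydrogen bond to the acetyl group and it displaces bromide from the secondary halide; the isopropyl group marks the future C4 oxygen for later selective cleavage.

Step 2
Reactants: 2 1-[4-methoxy-2-(propan-2-yloxy)phenyl]ethan-1-one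
Product: 3 1-[5-bromo-4-methoxy-2-(propan-2-yloxy)phenyl]ethan-1-one
Conditions: N-bromosuccinimide, MeCN, 0 °C → rt
Reagents that add atoms: N-bromosuccinimide, O=C1CCC(=O)N1Br
Why: Electrophilic aromatic bromination goes to C5, which is para to the isopropoxy group, ortho to the methoxy group and meta to the acetyl group, while C3 is shielded between two alkoxy groups; the bromide also blocks the most nucleophilic ring position for the next step.

Step 3
Reactants: 3 1-[5-bromo-4-methoxy-2-(propan-2-yloxy)phenyl]ethan-1-one
Product: 4 methyl 2-[5-bromo-4-methoxy-2-(propan-2-yloxy)phenyl]acetate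
Conditions: PhI(OAc)2, H2SO4, HC(OMe)3, 60 °C; aq NaHCO3
Reagents that add atoms: trimethyl orthoformate, COC(OC)OC; water, O
Why: Oxidative 1,2-aryl migration of an aryl methyl ketone with a trivalent iodine oxidant in acidic trimethyl orthoformate, in which the ketone reacts at its α-carbon with the iodine reagent, the electron-rich dialkoxyaryl group shifts to that carbon as iodobenzene leaves, and the methyl ester is released on aqueous work-up.

Step 4
Reactants: 5 4-hydroxy-2-methoxybenzoic acid
Product: 7 2-methoxy-4-(triisopropylsilyloxy)benzoic acid, via bis-silyl ester 6 (not isolated)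
Conditions: i-Pr3SiCl (2.3 equiv), imidazole, DMF, rt; then AcOH/THF/H2O, rt
Reagents that add atoms: triisopropylsilyl chloride, CC(C)[Si](Cl)(C(C)C)C(C)C
Why: Silylation of both the phenol and the acid followed by selective hydrolysis of the much more labile silyl ester in aqueous acetic acid leaves the bulky aryl silyl ether, which resists amide bases and hinders lithiation next to it.

Step 5
Reactants: 7 2-methoxy-4-(triisopropylsilyloxy)benzoic acid
Product: 8 2-methoxy-4-(triisopropylsilyloxy)benzoyl chloride
Conditions: (COCl)2, DMF (cat.), CH2Cl2, 0 °C → rt; used crude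
Reagents that add atoms: oxalyl chloride, O=C(Cl)C(=O)Cl
Why: Acid chloride formation through the Vilsmeier-type chloroiminium catalyst from oxalyl chloride and DMF, under which the hindered aryl silyl ether should survive the HCl formed.

Step 6
Reactants: 4 methyl 2-[5-bromo-4-methoxy-2-(propan-2-yloxy)phenyl]acetate; 8 2-methoxy-4-(triisopropylsilyloxy)benzoyl chloride
Product: 11 methyl 2-[5-bromo-4-methoxy-2-(propan-2-yloxy)phenyl]-3-[2-methoxy-4-(triisopropylsilyloxy)phenyl]-3-oxopropanoate, via sodium ester enolate 9 (not isolated), via sodium keto ester enolate 10 (not isolated)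
Conditions: NaN(SiMe3)2 (2.2 equiv), THF, −78 °C; then 8, −78 → 0 °C; aq NH4Cl
Reagents that add atoms: none
Why: Crossed Claisen-type C-acylation, in which the silylamide converts 4 into sodium enolate 9, this attacks the aroyl chloride at carbon, and the second equivalent of base turns the more acidic product into sodium enolate 10 so that it is not acylated again and is recovered as racemic 11 on protonation.

Step 7
Reactants: 11 methyl 2-[5-bromo-4-methoxy-2-(propan-2-yloxy)phenyl]-3-[2-methoxy-4-(triisopropylsilyloxy)phenyl]-3-oxopropanoate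
Product: 15 methyl 6-methoxy-2-[2-methoxy-4-(triisopropylsilyloxy)phenyl]-4-(propan-2-yloxy)-1-benzofuran-3-carboxylate, via lithium keto ester enolate 12 (not isolated), via aryne enolate 13 (not isolated), via C7 aryllithium 14 (not isolated)
Conditions: lithium 2,2,6,6-tetramethylpiperidide (4 equiv, from n-BuLi and 2,2,6,6-tetramethylpiperidine), THF, −78 → 0 °C; aq NH4Cl
Reagents that add atoms: none
Why: The first equivalent of base gives chelated lithium enolate 12; a further equivalent removes the only hydrogen ortho to bromine (at the future C7a) and loss of LiBr gives aryne 13, whose carbon next to the side chain is attacked by the ketone-derived enolate oxygen to form O1–C7a and aryllithium 14, which is protonated at C7 by 2,2,6,6-tetramethylpiperidine or on quench. The closest known reaction type is aryne ring closure by a tethered heteroatom or enolate nucleophile, as in the amide-base cyclisation of haloaryl amides to benzoxazoles and of haloaryl ketones to benzofurans; here it is applied to a meta-bromo α-aryl β-keto ester. The furan ring closes in a 5-exo-dig sense on the strained aryne bond, through the in-plane lone pair of the enolate oxygen with the enolate C=C inside the new ring. No stereocentre is formed, and the one in 11 is erased on enolisation. The step needs attack by oxygen at C7a and by the ketone oxygen in preference to the ester oxygen: carbon attack would need a three-membered ring and attack at C7 a meta bridge, the C6 methoxy group polarises the aryne so that the negative charge develops at C7 beside it, and the ketone oxygen carries most of the enolate charge and alone leads to an aromatic furan. The hindered amide base should not add to the aryne, and lithiation between the two alkoxy groups of ring A, slowed by the isopropoxy group, is reversible and is undone on work-up.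

Step 8
Reactants: 15 methyl 6-methoxy-2-[2-methoxy-4-(triisopropylsilyloxy)phenyl]-4-(propan-2-yloxy)-1-benzofuran-3-carboxylate
Product: 16 methyl 4-hydroxy-6-methoxy-2-[2-methoxy-4-(triisopropylsilyloxy)phenyl]-1-benzofuran-3-carboxylate
Conditions: BCl3 (2 equiv), CH2Cl2, −78 → −20 °C; aq NaHCO3
Reagents that add atoms: none
Why: Lewis acid dealkylation, in which BCl3 cleaves a secondary alkyl aryl ether far faster than methyl aryl ethers and is also held by the neighbouring ester carbonyl next to the C4 oxygen, so that only the isopropyl group should leave while the two methyl ethers, the methyl ester and the aryl silyl ether stay.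

Step 9
Reactants: 16 methyl 4-hydroxy-6-methoxy-2-[2-methoxy-4-(triisopropylsilyloxy)phenyl]-1-benzofuran-3-carboxylate
Product: 17 methyl 6-methoxy-2-[2-methoxy-4-(triisopropylsilyloxy)phenyl]-4-[(2-methylbut-3-yn-2-yl)oxy]-1-benzofuran-3-carboxylate
Conditions: 3-chloro-3-methylbut-1-yne, DBU, CuCl2·2H2O (cat.), MeCN, 0 °C → rt
Reagents that add atoms: 3-chloro-3-methylbut-1-yne, CC(C)(Cl)C#C
Why: Copper-catalysed propargylic etherification of a phenol with a tertiary propargylic chloride under amidine base is the standard way to aryl 1,1-dimethylpropargyl ethers, and the phenoxide is the only nucleophile present.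

Step 10
Reactants: 17 methyl 6-methoxy-2-[2-methoxy-4-(triisopropylsilyloxy)phenyl]-4-[(2-methylbut-3-yn-2-yl)oxy]-1-benzofuran-3-carboxylate
Product: 18 methyl 6-methoxy-2-[2-methoxy-4-(triisopropylsilyloxy)phenyl]-4-[(2-methylbut-3-en-2-yl)oxy]-1-benzofuran-3-carboxylate
Conditions: H2 (1 atm), Pd/CaCO3 poisoned with Pb(OAc)2, quinoline, EtOAc, rt
Reagents that add atoms: none
Why: Lindlar semihydrogenation should stop at the terminal alkene because the poisoned palladium surface binds the alkyne much more strongly than the alkene, and the arenes, ester and silyl ether are inert.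

Step 11
Reactants: 18 methyl 6-methoxy-2-[2-methoxy-4-(triisopropylsilyloxy)phenyl]-4-[(2-methylbut-3-en-2-yl)oxy]-1-benzofuran-3-carboxylate
Product: 20 methyl 4-hydroxy-6-methoxy-2-[2-methoxy-4-(triisopropylsilyloxy)phenyl]-5-(3-methylbut-2-en-1-yl)-1-benzofuran-3-carboxylate, via dienone 19 (not isolated)
Conditions: N,N-diethylaniline, 140 °C
Reagents that add atoms: none
Why: Aromatic Claisen rearrangement, in which the [3,3] shift carries the allyl unit to C5, the only ortho position that bears hydrogen (the other is the ring-fusion carbon C3a), with allylic inversion so that the 1,1-dimethylallyl ether arrives as the 3-methylbut-2-enyl group in dienone 19, which tautomerises to the phenol, while the amine solvent suppresses acid-catalysed chroman formation.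

Step 12
Reactants: 20 methyl 4-hydroxy-6-methoxy-2-[2-methoxy-4-(triisopropylsilyloxy)phenyl]-5-(3-methylbut-2-en-1-yl)-1-benzofuran-3-carboxylate
Product: 21 3-(hydroxymethyl)-6-methoxy-2-[2-methoxy-4-(triisopropylsilyloxy)phenyl]-5-(3-methylbut-2-en-1-yl)-1-benzofuran-4-ol
Conditions: i-Bu2AlH (4 equiv), CH2Cl2, −78 → 0 °C; aq potassium sodium tartrate
Reagents that add atoms: none
Why: Ester reduction with the aluminium hydride, in which the first equivalent deprotonates the phenol and the excess reduces the methyl ester through the aldehyde to the primary alcohol at low temperature, leaving the trisubstituted alkene and the silyl ether alone.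

Step 13
Reactants: 21 3-(hydroxymethyl)-6-methoxy-2-[2-methoxy-4-(triisopropylsilyloxy)phenyl]-5-(3-methylbut-2-en-1-yl)-1-benzofuran-4-ol
Product: 22 4-hydroxy-6-methoxy-2-[2-methoxy-4-(triisopropylsilyloxy)phenyl]-5-(3-methylbut-2-en-1-yl)-1-benzofuran-3-carbaldehyde
Conditions: activated MnO2 (excess), CH2Cl2, rt
Reagents that add atoms: none
Why: Activated MnO2 oxidises the benzylic-type hydroxymethyl group on the furan ring to the aldehyde and should stop there, the new formyl group being held by a hydrogen bond to the C4 hydroxyl.

Step 14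
Reactants: 22 4-hydroxy-6-methoxy-2-[2-methoxy-4-(triisopropylsilyloxy)phenyl]-5-(3-methylbut-2-en-1-yl)-1-benzofuran-3-carbaldehyde
Product: 23 4-hydroxy-2-(4-hydroxy-2-methoxyphenyl)-6-methoxy-5-(3-methylbut-2-en-1-yl)-1-benzofuran-3-carbaldehyde
Conditions: Bu4NF, AcOH, THF, 0 °C
Reagents that add atoms: none
Why: Fluoride-induced cleavage of the aryl silyl ether is driven by the strong Si–F bond, and the acetic acid buffer keeps the aldehyde and the two free phenols away from strongly basic fluoride.

**Compound list**

1 | 1-(2-hydroxy-4-methoxyphenyl)ethan-1-one (paeonol) | CC(=O)c1ccc(OC)cc1O | starting material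
2 | 1-[4-methoxy-2-(propan-2-yloxy)phenyl]ethan-1-one | CC(=O)c1ccc(OC)cc1OC(C)C | intermediate
3 | 1-[5-bromo-4-methoxy-2-(propan-2-yloxy)phenyl]ethan-1-one | CC(=O)c1cc(Br)c(OC)cc1OC(C)C | intermediate
4 | methyl 2-[5-bromo-4-methoxy-2-(propan-2-yloxy)phenyl]acetate | COC(=O)Cc1cc(Br)c(OC)cc1OC(C)C | intermediate
5 | 4-hydroxy-2-methoxybenzoic acid | COc1cc(O)ccc1C(=O)O | starting material
6 | triisopropylsilyl 2-methoxy-4-(triisopropylsilyloxy)benzoate | COc1cc(O[Si](C(C)C)(C(C)C)C(C)C)ccc1C(=O)O[Si](C(C)C)(C(C)C)C(C)C | intermediate (not isolated)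
7 | 2-methoxy-4-(triisopropylsilyloxy)benzoic acid | COc1cc(O[Si](C(C)C)(C(C)C)C(C)C)ccc1C(=O)O | intermediate
8 | 2-methoxy-4-(triisopropylsilyloxy)benzoyl chloride | COc1cc(O[Si](C(C)C)(C(C)C)C(C)C)ccc1C(=O)Cl | intermediate
9 | sodium enolate of 4 | COC(O[Na])=Cc1cc(Br)c(OC)cc1OC(C)C | intermediate (not isolated)
10 | sodium enolate of 11, drawn with sodium on the ketone oxygen | COC(=O)C(=C(O[Na])c1ccc(O[Si](C(C)C)(C(C)C)C(C)C)cc1OC)c1cc(Br)c(OC)cc1OC(C)C | intermediate (not isolated)
11 | methyl 2-[5-bromo-4-methoxy-2-(propan-2-yloxy)phenyl]-3-[2-methoxy-4-(triisopropylsilyloxy)phenyl]-3-oxopropanoate (racemic) | COC(=O)C(C(=O)c1ccc(O[Si](C(C)C)(C(C)C)C(C)C)cc1OC)c1cc(Br)c(OC)cc1OC(C)C | intermediate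
12 | lithium enolate of 11, drawn with lithium on the ketone oxygen | COC(=O)C(=C(O[Li])c1ccc(O[Si](C(C)C)(C(C)C)C(C)C)cc1OC)c1cc(Br)c(OC)cc1OC(C)C | intermediate (not isolated)
13 | aryne enolate: 12 with the C5–Br and C6–H of the bromoarene replaced by an aryne bond | COC(=O)C(=C(O[Li])c1ccc(O[Si](C(C)C)(C(C)C)C(C)C)cc1OC)C1=C(OC(C)C)C=C(OC)C#C1 | intermediate (not isolated)
14 | methyl 7-lithio-6-methoxy-2-[2-methoxy-4-(triisopropylsilyloxy)phenyl]-4-(propan-2-yloxy)-1-benzofuran-3-carboxylate | COC(=O)c1c(-c2ccc(O[Si](C(C)C)(C(C)C)C(C)C)cc2OC)oc2c([Li])c(OC)cc(OC(C)C)c12 | intermediate (not isolated)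
15 | methyl 6-methoxy-2-[2-methoxy-4-(triisopropylsilyloxy)phenyl]-4-(propan-2-yloxy)-1-benzofuran-3-carboxylate | COC(=O)c1c(-c2ccc(O[Si](C(C)C)(C(C)C)C(C)C)cc2OC)oc2cc(OC)cc(OC(C)C)c12 | intermediate
16 | methyl 4-hydroxy-6-methoxy-2-[2-methoxy-4-(triisopropylsilyloxy)phenyl]-1-benzofuran-3-carboxylate | COC(=O)c1c(-c2ccc(O[Si](C(C)C)(C(C)C)C(C)C)cc2OC)oc2cc(OC)cc(O)c12 | intermediate
17 | methyl 6-methoxy-2-[2-methoxy-4-(triisopropylsilyloxy)phenyl]-4-[(2-methylbut-3-yn-2-yl)oxy]-1-benzofuran-3-carboxylate | COC(=O)c1c(-c2ccc(O[Si](C(C)C)(C(C)C)C(C)C)cc2OC)oc2cc(OC)cc(OC(C)(C)C#C)c12 | intermediate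
18 | methyl 6-methoxy-2-[2-methoxy-4-(triisopropylsilyloxy)phenyl]-4-[(2-methylbut-3-en-2-yl)oxy]-1-benzofuran-3-carboxylate | COC(=O)c1c(-c2ccc(O[Si](C(C)C)(C(C)C)C(C)C)cc2OC)oc2cc(OC)cc(OC(C)(C)C=C)c12 | intermediate
19 | methyl 6-methoxy-2-[2-methoxy-4-(triisopropylsilyloxy)phenyl]-5-(3-methylbut-2-en-1-yl)-4-oxo-4,5-dihydro-1-benzofuran-3-carboxylate (racemic at C5) | COC(=O)C1=C(c2ccc(O[Si](C(C)C)(C(C)C)C(C)C)cc2OC)OC2=C1C(=O)C(CC=C(C)C)C(OC)=C2 | intermediate (not isolated)
20 | methyl 4-hydroxy-6-methoxy-2-[2-methoxy-4-(triisopropylsilyloxy)phenyl]-5-(3-methylbut-2-en-1-yl)-1-benzofuran-3-carboxylate | COC(=O)c1c(-c2ccc(O[Si](C(C)C)(C(C)C)C(C)C)cc2OC)oc2cc(OC)c(CC=C(C)C)c(O)c12 | intermediate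
21 | 3-(hydroxymethyl)-6-methoxy-2-[2-methoxy-4-(triisopropylsilyloxy)phenyl]-5-(3-methylbut-2-en-1-yl)-1-benzofuran-4-ol | OCc1c(-c2ccc(O[Si](C(C)C)(C(C)C)C(C)C)cc2OC)oc2cc(OC)c(CC=C(C)C)c(O)c12 | intermediate
22 | 4-hydroxy-6-methoxy-2-[2-methoxy-4-(triisopropylsilyloxy)phenyl]-5-(3-methylbut-2-en-1-yl)-1-benzofuran-3-carbaldehyde | O=Cc1c(-c2ccc(O[Si](C(C)C)(C(C)C)C(C)C)cc2OC)oc2cc(OC)c(CC=C(C)C)c(O)c12 | intermediate
23 | 4-hydroxy-2-(4-hydroxy-2-methoxyphenyl)-6-methoxy-5-(3-methylbut-2-en-1-yl)-1-benzofuran-3-carbaldehyde | COc1cc(O)ccc1-c1oc2cc(OC)c(CC=C(C)C)c(O)c2c1C=O | target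

**Step count**

Total: 14 steps. Longest linear sequence: 12 steps (steps 1, 2, 3, 6, 7, 8, 9, 10, 11, 12, 13, 14 from paeonol 1); the ring B branch from 5 (steps 4 and 5) joins at step 6.

**Steps most likely to fail, with fallbacks**

Step 7 (aryne ring closure).
- What may go wrong: deprotonation ortho to bromine on the already anionic enolate may be too slow, so that the base is used up in unproductive ring lithiation. The chelated, U-shaped keto ester enolate may also fail to turn its ketone oxygen toward the aryne before the aryne is lost to intermolecular addition.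
- Fallback: it sets out from acid chloride 8 and comes back to the route at phenol 16. Acylation of potassium methyl malonate with 8 (MgCl2, Et3N, MeCN, then acidic work-up with loss of CO2) should give methyl 3-[2-methoxy-4-(triisopropylsilyloxy)phenyl]-3-oxopropanoate F1. Iron-catalysed oxidative coupling and annulation of F1 with purchased 3,5-dimethoxyphenol (COc1cc(O)cc(OC)c1; FeCl3·6H2O cat., di-tert-butyl peroxide, 1,2-dichloroethane, 100 °C) joins the phenol ortho carbon to the keto ester α-carbon and condenses the phenol oxygen onto the ketone. This should give methyl 4,6-dimethoxy-2-[2-methoxy-4-(triisopropylsilyloxy)phenyl]-1-benzofuran-3-carboxylate F2, so that O1 is bought with the phenol and no aryl C–O bond has to be made. BCl3 (CH2Cl2, −78 → 0 °C), held between the ester carbonyl and the peri C4 oxygen, should then remove the C4 methyl group alone and give 16.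

Step 9 (O-alkylation with the tertiary propargylic chloride).
- What may go wrong: the phenoxide of 16, hydrogen-bonded to and crowded by the peri ester, may react too slowly, so that the tertiary electrophile is consumed by elimination instead of etherification.
- Fallback: it sets out from phenol 16 and comes back at allyl ether 18, so that propargyl ether 17 and step 10 are not needed. Tsuji–Trost O-allylation with tert-butyl 2-methylbut-3-en-2-yl carbonate (CC(C)(C)OC(=O)OC(C)(C)C=C) and Pd(PPh3)4 in THF at 0 °C forms a 1,1-dimethylallyl palladium complex. The phenoxide released on decarboxylation attacks its more substituted end and should give the tertiary ether 18 directly. This detour makes no compound outside the list (F0).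

Step 3 (oxidative aryl migration).
- What may go wrong: attack of the trivalent iodine electrophile on the electron-rich ring, or acid-induced loss of the isopropyl group, may compete with the aryl shift.
- Fallback: it sets out from ketone 3 and comes back at ester 4. A Willgerodt–Kindler reaction (S8, morpholine, 130 °C) should give 2-[5-bromo-4-methoxy-2-(propan-2-yloxy)phenyl]-1-(morpholin-4-yl)ethane-1-thione F3. Hydrolysis (KOH, EtOH/H2O, reflux) gives 2-[5-bromo-4-methoxy-2-(propan-2-yloxy)phenyl]acetic acid F4, and Fischer esterification (MeOH, H2SO4 cat., reflux) returns 4.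

**Further compounds**

F1 | step 7 | methyl 3-[2-methoxy-4-(triisopropylsilyloxy)phenyl]-3-oxopropanoate | COC(=O)CC(=O)c1ccc(O[Si](C(C)C)(C(C)C)C(C)C)cc1OC
F2 | step 7 | methyl 4,6-dimethoxy-2-[2-methoxy-4-(triisopropylsilyloxy)phenyl]-1-benzofuran-3-carboxylate | COC(=O)c1c(-c2ccc(O[Si](C(C)C)(C(C)C)C(C)C)cc2OC)oc2cc(OC)cc(OC)c12
F0 | step 9 | none | none
F3 | step 3 | 2-[5-bromo-4-methoxy-2-(propan-2-yloxy)phenyl]-1-(morpholin-4-yl)ethane-1-thione | S=C(Cc1cc(Br)c(OC)cc1OC(C)C)N1CCOCC1
F4 | step 3 | 2-[5-bromo-4-methoxy-2-(propan-2-yloxy)phenyl]acetic acid | OC(=O)Cc1cc(Br)c(OC)cc1OC(C)C
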